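## Retrosynthetic overview

1. Target ⇐ reagent-controlled reduction of an aryl ketone (sets C7') and global desilylation of a trans-3-aroyl-4-[(S)-aryl(silyloxy)methyl]tetrahydrofuran.
2. That tetrahydrofuran ⇐ oxidative six-to-five ring contraction of a 4-aryl-3-substituted 3,6-dihydro-2H-pyran: ring carbon C3 shifts from C4 to C5, and C4 leaves the ring as the aroyl carbon (sets C8'). This is the only ring-forming event; the benzene rings and the oxane ring are bought.
3. Dihydropyran ⇐ kinetic enol triflate and Negishi arylation of the O-silylated aldol adduct.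
4. Aldol adduct ⇐ D-proline anti-aldol of oxan-4-one with the O-silyl vanillin-type aldehyde (sets C7 and C8).
5. Both aryl pieces ⇐ one aryl bromide from catechol (methylation, para-bromination, silylation), used once as aldehyde precursor and once as arylzinc precursor.

Assumption and shorthand: a one-pot sequence without isolation counts as one step; TBS = tert-butyldimethylsilyl; Ar = 4-(TBSO)-3-methoxyphenyl; C7/C8 = carbinol and ring carbon of the (S)-carbinol arm, C7'/C8' = those of the (R)-carbinol arm, C9/C9' = ring CH2.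

## Route

Step 1
Reactants: 1 catechol (benzene-1,2-diol)
Product: 2 guaiacol (2-methoxyphenol)
Conditions: MeI (1.0 equiv), K2CO3, acetone, reflux
Reagents that add atoms: iodomethane CI
Why: Williamson O-methylation; with one equivalent of MeI the monoether dominates and is freed from veratrole and catechol by acid–base extraction.

Step 2
Reactants: 2 guaiacol
Product: 4 (4-bromo-2-methoxyphenoxy)(tert-butyl)dimethylsilane, via 4-bromo-2-methoxyphenol 3 (not isolated)
Conditions: NBS (1.0 equiv), DMF, 0 °C; then imidazole, TBSCl, 20 °C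
Reagents that add atoms: N-bromosuccinimide O=C1CCC(=O)N1Br; tert-butyl(chloro)dimethylsilane CC(C)(C)[Si](C)(C)Cl
Why: Electrophilic aromatic bromination goes para to the free hydroxyl (the stronger donor), and imidazole-promoted silylation of the phenol in the same pot gives the aryl bromide ready for metalation.

Step 3
Reactants: 4 (4-bromo-2-methoxyphenoxy)(tert-butyl)dimethylsilane
Product: 7 4-(TBSO)-3-methoxybenzaldehyde, via aryllithium 5 (not isolated), via lithium hemiaminal alkoxide 6 (not isolated)
Conditions: n-BuLi, THF, −78 °C; DMF, −78 → 0 °C; H2O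
Reagents that add atoms: N,N-dimethylformamide CN(C)C=O
Why: Bromine–lithium exchange then Bouveault formylation; the aryl silyl ether is inert at −78 °C and the aldehyde is released when the hemiaminal alkoxide is hydrolysed.

Step 4
Reactants: 7 4-(TBSO)-3-methoxybenzaldehyde; 8 tetrahydro-4H-pyran-4-one (oxan-4-one)
Product: 9 (3R)-3-[(S)-Ar(hydroxy)methyl]oxan-4-one
Conditions: D-proline (30 mol%), 8 (5 equiv), DMSO, 20 °C, 4 d
Reagents that add atoms: none
Why: Proline enamine aldol through the Houk–List chair transition state: the (E)-enamine of 8 attacks the aldehyde face held by the carboxylic acid, which with D-proline gives the anti adduct with C8 = R and C7 = S (mirror image of the well-documented L-proline series).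

Step 5
Reactants: 9 (3R)-3-[(S)-Ar(hydroxy)methyl]oxan-4-one
Product: 10 (3R)-3-[(S)-Ar(TBSO)methyl]oxan-4-one
Conditions: TBSOTf, 2,6-lutidine, CH2Cl2, −78 °C
Reagents that add atoms: tert-butyldimethylsilyl trifluoromethanesulfonate CC(C)(C)[Si](C)(C)OS(=O)(=O)C(F)(F)F
Why: Silyl triflate silylation of the secondary alcohol at −78 °C is faster than retro-aldol or enolisation, so both stereocentres are kept and the hydroxyl is masked for the enolate and oxidation chemistry.

Step 6
Reactants: 10 (3R)-3-[(S)-Ar(TBSO)methyl]oxan-4-one; 4 (4-bromo-2-methoxyphenoxy)(tert-butyl)dimethylsilane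
Product: 15 (3R)-4-Ar-3-[(S)-Ar(TBSO)methyl]-3,6-dihydro-2H-pyran, via potassium enolate 11 (not isolated), via enol triflate 12 (not isolated), via arylmagnesium bromide 13 (not isolated), via arylzinc chloride 14 (not isolated)
Conditions: KN(SiMe3)2, THF, −78 °C; Comins' reagent [N-(5-chloropyridin-2-yl)bis(trifluoromethanesulfonimide)], −78 °C; then ArZnCl (from 4: Mg turnings, LiCl, THF, 25 °C; then ZnCl2, 0 °C), Pd(OAc)2 (5 mol%), SPhos (10 mol%), 50 °C
Reagents that add atoms: none
Why: Kinetic deprotonation at the unsubstituted α'-CH2 and O-triflation fix the double bond away from C8, magnesium insertion into 4 followed by transmetalation to zinc gives a mild aryl nucleophile, and Negishi coupling (oxidative addition to zerovalent palladium, transmetalation from zinc, reductive elimination) puts the second aryl group on C4 under non-basic conditions that spare the silyl ethers.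

Step 7
Reactants: 15 (3R)-4-Ar-3-[(S)-Ar(TBSO)methyl]-3,6-dihydro-2H-pyran
Product: 16 Ar[(3R,4R)-4-[(S)-Ar(TBSO)methyl]oxolan-3-yl]methanone
Conditions: PhI(OH)OTs (1.1 equiv), 2,6-di-tert-butylpyridine, MeCN–H2O 9:1, −20 → 0 °C
Reagents that add atoms: water O
Why: Proposed new method: the electrophilic trivalent-iodine reagent adds to C5 of the electron-rich styrene-type alkene on the face opposite the pseudoaxial C3 side chain while water adds to benzylic C4 and supplies the future ketone oxygen; in the chair with the C5–I bond equatorial the C3–C4 ring bond is antiperiplanar to it, so C3 migrates to C5 with inversion at C5 as iodobenzene leaves (semipinacol 1,2-shift; aryl cannot migrate because it is cis to iodine), which contracts the oxane to the oxolane, turns C4 into the exocyclic aryl ketone and sets C8' trans to the side chain; the closest known reaction type is the oxidative ring contraction of 1-arylcycloalkenes and 1,2-dihydronaphthalenes with Koser's reagent or thallium trinitrate, which has not been shown on a 4-aryl-3,6-dihydro-2H-pyran or under control of a neighbouring stereocentre.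

Step 8
Reactants: 16 Ar[(3R,4R)-4-[(S)-Ar(TBSO)methyl]oxolan-3-yl]methanone
Product: 18 (S)-(4-hydroxy-3-methoxyphenyl)[(3R,4R)-4-[(R)-hydroxy(4-hydroxy-3-methoxyphenyl)methyl]oxolan-3-yl]methanol, via tris-silyl alcohol 17 (not isolated)
Conditions: Me-CBS oxazaborolidine (0.5 equiv) of the enantiomeric series that gives 17, BH3·SMe2, THF, −20 °C; MeOH; then Bu4NF, AcOH, THF, 0 → 20 °C
Reagents that add atoms: none
Why: Corey–Bakshi–Shibata reduction: with aryl as the large ketone substituent the oxazaborolidine–borane complex of the required handedness delivers hydride to the face that gives the (R)-carbinol at C7' under reagent control, and buffered fluoride then cleaves the three silyl ethers without acid- or base-induced ionisation of the p-hydroxybenzylic alcohols.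

## Compound list

1 | catechol (benzene-1,2-diol) | Oc1ccccc1O | starting material
2 | guaiacol (2-methoxyphenol) | COc1ccccc1O | intermediate
3 | 4-bromo-2-methoxyphenol | COc1cc(Br)ccc1O | intermediate (not isolated)
4 | (4-bromo-2-methoxyphenoxy)(tert-butyl)dimethylsilane | COc1cc(Br)ccc1O[Si](C)(C)C(C)(C)C | intermediate
5 | [4-(TBSO)-3-methoxyphenyl]lithium | COc1cc([Li])ccc1O[Si](C)(C)C(C)(C)C | intermediate (not isolated)
6 | lithium (dimethylamino)[4-(TBSO)-3-methoxyphenyl]methanolate | COc1cc(ccc1O[Si](C)(C)C(C)(C)C)C(O[Li])N(C)C | intermediate (not isolated)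
7 | 4-[(tert-butyldimethylsilyl)oxy]-3-methoxybenzaldehyde | COc1cc(C=O)ccc1O[Si](C)(C)C(C)(C)C | intermediate
8 | tetrahydro-4H-pyran-4-one (oxan-4-one) | O=C1CCOCC1 | starting material
9 | (3R)-3-[(S)-Ar(hydroxy)methyl]oxan-4-one | O=C1CCOC[C@@H]1[C@H](O)c1ccc(O[Si](C)(C)C(C)(C)C)c(OC)c1 | intermediate
10 | (3R)-3-[(S)-Ar(TBSO)methyl]oxan-4-one | O=C1CCOC[C@@H]1[C@H](O[Si](C)(C)C(C)(C)C)c1ccc(O[Si](C)(C)C(C)(C)C)c(OC)c1 | intermediate
11 | potassium (3R)-3-[(S)-Ar(TBSO)methyl]-3,6-dihydro-2H-pyran-4-olate | [K+].[O-]C1=CCOC[C@@H]1[C@H](O[Si](C)(C)C(C)(C)C)c1ccc(O[Si](C)(C)C(C)(C)C)c(OC)c1 | intermediate (not isolated)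
12 | (3R)-3-[(S)-Ar(TBSO)methyl]-3,6-dihydro-2H-pyran-4-yl trifluoromethanesulfonate | FC(F)(F)S(=O)(=O)OC1=CCOC[C@@H]1[C@H](O[Si](C)(C)C(C)(C)C)c1ccc(O[Si](C)(C)C(C)(C)C)c(OC)c1 | intermediate (not isolated)
13 | bromido[4-(TBSO)-3-methoxyphenyl]magnesium | COc1cc([Mg]Br)ccc1O[Si](C)(C)C(C)(C)C | intermediate (not isolated)
14 | chlorido[4-(TBSO)-3-methoxyphenyl]zinc | COc1cc([Zn]Cl)ccc1O[Si](C)(C)C(C)(C)C | intermediate (not isolated)
15 | (3R)-4-Ar-3-[(S)-Ar(TBSO)methyl]-3,6-dihydro-2H-pyran | COc1cc(ccc1O[Si](C)(C)C(C)(C)C)C1=CCOC[C@@H]1[C@H](O[Si](C)(C)C(C)(C)C)c1ccc(O[Si](C)(C)C(C)(C)C)c(OC)c1 | intermediate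
16 | Ar[(3R,4R)-4-[(S)-Ar(TBSO)methyl]oxolan-3-yl]methanone | COc1cc(ccc1O[Si](C)(C)C(C)(C)C)[C@@H](O[Si](C)(C)C(C)(C)C)[C@H]1COC[C@@H]1C(=O)c1ccc(O[Si](C)(C)C(C)(C)C)c(OC)c1 | intermediate
17 | (R)-Ar[(3R,4R)-4-[(S)-Ar(TBSO)methyl]oxolan-3-yl]methanol | COc1cc(ccc1O[Si](C)(C)C(C)(C)C)[C@@H](O[Si](C)(C)C(C)(C)C)[C@H]1COC[C@@H]1[C@@H](O)c1ccc(O[Si](C)(C)C(C)(C)C)c(OC)c1 | intermediate (not isolated)
18 | (S)-(4-hydroxy-3-methoxyphenyl)[(3R,4R)-4-[(R)-hydroxy(4-hydroxy-3-methoxyphenyl)methyl]oxolan-3-yl]methanol | COc1cc([C@@H](O)[C@H]2COC[C@@H]2[C@@H](O)c2ccc(O)c(OC)c2)ccc1O | target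

## Step count and risks

Total step count: 8 (steps 2, 3, 6 and 8 are one-pot sequences).
Longest linear sequence: 8 (1 → 2 → 4 → 7 → 9 → 10 → 15 → 16 → 18; bromide 4 also feeds step 6).

Steps most likely to fail:

**Step 4 (aldol with an electron-rich aldehyde).** Aldehyde 7 is a weak electrophile for enamine catalysis, so conversion may stall and long reaction times invite retro-aldol erosion of the anti ratio. The fallback sets out from 8 and uses a preformed enolate with Lewis-base catalysis. Me3SiCl, Et3N and NaI in MeCN give the silyl enol ether 4-[(trimethylsilyl)oxy]-3,6-dihydro-2H-pyran F1. SiCl4 with 1 mol% Hg(OAc)2 exchanges silicon to give the trichlorosilyl enolate 4-[(trichlorosilyl)oxy]-3,6-dihydro-2H-pyran F2. F2 adds to 7 with 10 mol% of a stilbene-1,2-diamine-derived chiral phosphoramide (the enantiomer that gives the 3R,1'S series) in CH2Cl2 at −78 °C through a closed chair siliconate transition state (anti). NaHCO3 work-up brings the sequence back to the route at 9.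

**Step 7 (the proposed ring contraction).**
- Hydration of the benzylic cation syn to iodine would open a 1,2-aryl shift.
- The cation could fragment in a retro-Prins sense across C3–C7.
- The liberated sulfonic acid could ionise the benzylic silyl ether.
- The trivalent-iodine reagent could oxidise the electron-rich aryl silyl ethers instead of the alkene.
- Any cis ketone formed would be converged to trans with DBU, since C8' is α to the carbonyl.

The fallback uses known chemistry and sets out from 15. NBS in THF–H2O with NaHCO3 at 0 °C gives by anti addition the bromohydrin (3R,4R,5S)-5-bromo-4-Ar-3-[(S)-Ar(TBSO)methyl]oxan-4-ol F3. AgBF4 with 2,6-di-tert-butylpyridine in CH2Cl2 at −40 → 0 °C abstracts bromide and triggers the same ring-bond shift. This is the classical halohydrin semipinacol ring contraction of trans-2-halo-1-arylcyclohexanols, and it comes back to the route at 16.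

**Step 8 (reagent-controlled reduction).** A Felkin–Anh analysis of 16, with the ring carbon that carries the side chain as the large group, predicts the 7'S epimer. The catalyst must therefore override a mismatched substrate bias, and the α-branched alkyl group lowers CBS selectivity. The fallback sets out from 16 and accepts substrate control, then inverts. LiBH(s-Bu)3 in THF at −78 °C gives the epimeric alcohol (S)-Ar[(3R,4R)-4-[(S)-Ar(TBSO)methyl]oxolan-3-yl]methanol F4. Mitsunobu inversion (4-nitrobenzoic acid, PPh3, diisopropyl azodicarboxylate, toluene, −20 → 20 °C) gives (R)-Ar[(3R,4R)-4-[(S)-Ar(TBSO)methyl]oxolan-3-yl]methyl 4-nitrobenzoate F5. K2CO3 in MeOH removes the ester and both aryl silyl groups to give (R)-(4-hydroxy-3-methoxyphenyl)[(3R,4R)-4-[(S)-(4-hydroxy-3-methoxyphenyl)(TBSO)methyl]oxolan-3-yl]methanol F6. Bu4NF/AcOH then removes the last silyl group and the sequence comes back to the route at 18.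

## Further compounds

F1 | step 4 | 4-[(trimethylsilyl)oxy]-3,6-dihydro-2H-pyran | C[Si](C)(C)OC1=CCOCC1
F2 | step 4 | 4-[(trichlorosilyl)oxy]-3,6-dihydro-2H-pyran | Cl[Si](Cl)(Cl)OC1=CCOCC1
F3 | step 7 | (3R,4R,5S)-5-bromo-4-Ar-3-[(S)-Ar(TBSO)methyl]oxan-4-ol | COc1cc(ccc1O[Si](C)(C)C(C)(C)C)[C@@]1(O)[C@@H](Br)COC[C@@H]1[C@H](O[Si](C)(C)C(C)(C)C)c1ccc(O[Si](C)(C)C(C)(C)C)c(OC)c1
F4 | step 8 | (S)-Ar[(3R,4R)-4-[(S)-Ar(TBSO)methyl]oxolan-3-yl]methanol | COc1cc(ccc1O[Si](C)(C)C(C)(C)C)[C@@H](O[Si](C)(C)C(C)(C)C)[C@H]1COC[C@@H]1[C@H](O)c1ccc(O[Si](C)(C)C(C)(C)C)c(OC)c1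
F5 | step 8 | (R)-Ar[(3R,4R)-4-[(S)-Ar(TBSO)methyl]oxolan-3-yl]methyl 4-nitrobenzoate | COc1cc(ccc1O[Si](C)(C)C(C)(C)C)[C@@H](O[Si](C)(C)C(C)(C)C)[C@H]1COC[C@@H]1[C@@H](OC(=O)c1ccc(cc1)[N+]([O-])=O)c1ccc(O[Si](C)(C)C(C)(C)C)c(OC)c1
F6 | step 8 | (R)-(4-hydroxy-3-methoxyphenyl)[(3R,4R)-4-[(S)-(4-hydroxy-3-methoxyphenyl)(TBSO)methyl]oxolan-3-yl]methanol | COc1cc(ccc1O)[C@@H](O[Si](C)(C)C(C)(C)C)[C@H]1COC[C@@H]1[C@@H](O)c1ccc(O)c(OC)c1
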